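98.1 % of the Zb charged is accounted for on the late plateau of the autumn run if each Ze has taken two Zb and each Zf one. At 1 equiv this leaves 1.90 %, so I read Zb as the limiting reagent.

- autumn: Zc 0.45 M; Zb 1 equiv; run made earlier
- flask: Zc 0.30 M; Zb 1.00 equiv; time 15 d

autumn run (percent of the Zc charged)

| time / h | Ze / % | Zf / % |
|---|---|---|
| 3.00 | 26.4 | 13.2 |
| 5.00 | 30.8 | 18.0 |
| 10.0 | 33.6 | 24.2 |
| 20.0 | 33.8 | 31.8 |
| 40.0 | 33.3 | 30.2 |

(readings scatter by 1 percentage point)

- at the start none of Zc is in solution
- a reading or a percentage of Zf counts all its forms, free or not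

- ratio of Ze to Zf at 15 min
- ratio of Ze to Zf at 8.0 h
- ratio of Ze to Zf at 15 d
- which of Ze and Zf there is more of at 15 d

The gain of Ze over the gain of Zf, which I call the split, reads 2.00 up to 3.00 h but 0.452 between 5.00 h and 10.0 h. I take this fall to mean that the step to Ze needs Zb and the step to Zf does not, which makes the split at any moment a constant times [Zb]. The ratio at the end is then that constant times a mean of [Zb].

Integrating the falling curve isn't necessary. At equal equivalents I assume that the mean is a fixed fraction of the charge, so that the end ratio, divided by the starting concentration of Zc, gives that constant multiplied by that fraction, not the constant itself. I call this product the end-ratio slope 2.41 M⁻¹, a reading from the autumn plateau.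

For the flask at 0.30 M I reckon an end ratio of 0.722. The balance above then gives 40.9 % of Zf, more than the 29.5 % of Ze. The risk lies in the fixed fraction, but the mean would have to be 1.39 times my figure for the lead to change.

The forecast gives 2.3 at 15 min, 1.5 at 8.0 h and 1.08 at 15 d, with Ze ahead, on the ground that “both products appear stalled”. Its last ratio differs from mine.

The flask gives 2.67, 0.964 and 0.738, with Zf ahead at 40.4 % against 29.8 % of Ze.

    Za + Zb ⇌ Zd (K = 6.00 M⁻¹, k = 0.0530 M⁻¹ s⁻¹)
    Zb + Zd → Ze (k = 8.80 × 10⁻⁴ M⁻¹ s⁻¹)
    Zd → Zf (k = 9.10 × 10⁻⁵ s⁻¹)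
    Zc ⇌ Za, rate k4*(cs4 - [Za]) while solid is left; crystals form when [Za] > cs4 (solubility = 0.100 M, k = 6.70 × 10⁻⁴ s⁻¹)
    Zg ⇌ Zf, rate k5*(cs5 - [Zf]) while solid is left; crystals form when [Zf] > cs5 (solubility = 0.100 M, k = 0.00650 s⁻¹)

In the flask at 0.0380 d, Zd goes to Zf at 0.57 of the rate at which Zb takes it to Ze, a split of 1.75. By 15 d the ratio stands at 0.738, which, divided by the ratio of the Ze and Zf constants, is a mean [Zb] of 0.0763 M, a quarter of the charge. The end-ratio slope gave 0.722 for this flask. For the neighbour flask with 0.075 M of Zc at the same equivalents it gives 0.181, and that flask stands at 0.256.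

(The earlier runs and the new flask were computed for substances that don't exist; scatter was added.)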